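**Retrosynthetic overview**

1. The last disconnections are the protecting groups (three methyl ethers and one benzyl ester, all removed by BBr3) and the oxidation level of ring C: the isocoumarin comes from a 3,4-dihydroisocoumarin by opening the lactone, oxidising the C3 carbinol and closing again.
2. Ring C is built in one three-component palladium/norbornene step from aryl iodide 12, 1,2-epoxyheptane and CO, which forms C4a–C4, C8a–C1 and C1–O2.
3. The strategy rests on ring A (isocoumarin numbering): the ether oxygen on C8, the carbonyl carbon on C8a and the C4 methylene on C4a sit on three neighbouring carbons, so an iodide at C8a has the aryloxy group as its only ortho substituent and C4a–H as its only ortho C–H. Ring B (ether carbon C1', oxygen on C2', pentyl on C6') has no C–H next to the ether carbon and cannot divert the arylpalladium into a dibenzofuran.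
4. The diaryl ether comes from SNAr of ring B phenol 7 on 3-fluoro-4-nitroanisole, then nitro to amine to iodide. Ring B comes from olivetol by bromination at both positions flanking the pentyl chain, then one bromine becomes the benzyl ester and the other the hydroxyl.
5. Rings A and B are bought as arenes; ring C is the only ring formed (step 8).

Key step: step 8

**Remarks on the chemistry**

- The ring B carboxyl is carried as a benzyl ester. A 2,6-disubstituted alkyl benzoate resists mild saponification, and the β-resorcylic acid of the target decarboxylates on heating, so the ester is chosen to fall in the same cold BBr3 step as the methyl ethers.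
- The target has no stereocentre. Compounds 15 and 16 are racemic at C3.
- Palladium-bound species of the catalytic cycles are described in the Why lines and carry no compound numbers.

**Route**

Step 1
Reactants: 1 olivetol
Product: 2 1,3-dimethoxy-5-pentylbenzene
Conditions: MeI (3 equiv), K2CO3 (3 equiv), acetone, reflux
Reagents that add atoms: iodomethane CI
Why: Williamson O-methylation of both phenols with a mild carbonate base, which favours O- over C-alkylation of the resorcinol.

Step 2
Reactants: 2 1,3-dimethoxy-5-pentylbenzene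
Product: 3 2,4-dibromo-1,5-dimethoxy-3-pentylbenzene
Conditions: NBS (2.1 equiv), MeCN, 0 °C to rt
Reagents that add atoms: N-bromosuccinimide O=C1CCC(=O)N1Br
Why: Electrophilic aromatic bromination should enter twice para to a methoxy group, at the two ring positions that flank the pentyl chain, since the position between the two methoxy groups is the less reactive site of a 5-alkylresorcinol diether.

Step 3
Reactants: 3 2,4-dibromo-1,5-dimethoxy-3-pentylbenzene
Product: 5 benzyl 3-bromo-4,6-dimethoxy-2-pentylbenzoate, via aryllithium 4 (not isolated)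
Conditions: n-BuLi (1.0 equiv), THF, −78 °C; then cannulated into ClCO2Bn (2 equiv), THF, −78 °C to rt
Reagents that add atoms: benzyl chloroformate O=C(Cl)OCc1ccccc1; n-butyllithium [Li]CCCC (lithium of 4 only)
Why: Bromine–lithium exchange on one of the two equivalent bromides is fast at −78 °C, and the hindered aryllithium, added to excess chloroformate, should be acylated once to the ester (acylation of an organolithium with a chloroformate).

Step 4
Reactants: 5 benzyl 3-bromo-4,6-dimethoxy-2-pentylbenzoate
Product: 7 benzyl 3-hydroxy-4,6-dimethoxy-2-pentylbenzoate, via pinacol boronate 6 (not isolated)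
Conditions: B2pin2, Pd(OAc)2 (cat.), SPhos, KOAc, dioxane, 100 °C; then 30% H2O2, NaOH (aq), THF, 0 °C
Reagents that add atoms: hydrogen peroxide OO (hydroxyl oxygen of 7); bis(pinacolato)diboron CC1(C)OB(OC1(C)C)B1OC(C)(C)C(C)(C)O1 (boryl group of 6 only)
Why: Miyaura borylation with the biaryl phosphine SPhos suits a bromide flanked by two ortho substituents, and alkaline peroxide then turns the C–B bond into C–O by 1,2-migration of the aryl group, the doubly ortho-substituted benzyl ester being too hindered to be saponified in the cold.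

Step 5
Reactants: 7 benzyl 3-hydroxy-4,6-dimethoxy-2-pentylbenzoate; 8 3-fluoro-4-nitroanisole
Product: 9 benzyl 4,6-dimethoxy-3-(5-methoxy-2-nitrophenoxy)-2-pentylbenzoate
Conditions: K2CO3, DMF, 80 °C
Reagents that add atoms: none
Why: Nucleophilic aromatic substitution through a Meisenheimer adduct: the fluoride ortho to the nitro group is displaced by the phenoxide of 7, and the hindered benzyl ester does not react with carbonate.

Step 6
Reactants: 9 benzyl 4,6-dimethoxy-3-(5-methoxy-2-nitrophenoxy)-2-pentylbenzoate
Product: 10 benzyl 3-(2-amino-5-methoxyphenoxy)-4,6-dimethoxy-2-pentylbenzoate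
Conditions: Fe powder, AcOH, EtOH, 70 °C
Reagents that add atoms: none
Why: Béchamp-type reduction by iron in acetic acid converts the nitro group into the aniline without touching the benzyl ester, which catalytic hydrogenation would endanger.

Step 7
Reactants: 10 benzyl 3-(2-amino-5-methoxyphenoxy)-4,6-dimethoxy-2-pentylbenzoate
Product: 12 benzyl 3-(2-iodo-5-methoxyphenoxy)-4,6-dimethoxy-2-pentylbenzoate, via diazonium tosylate 11 (not isolated)
Conditions: p-TsOH·H2O (3 equiv), NaNO2 (2 equiv), KI (2.5 equiv), MeCN/H2O, 10 °C to rt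
Reagents that add atoms: potassium iodide [K+].[I-]; sodium nitrite [Na+].[O-]N=O (second nitrogen of 11 only)
Why: Sandmeyer-type iodination: diazotisation in the presence of a sulfonic acid gives a stable diazonium salt that iodide replaces without copper, and acid of this strength at room temperature leaves the ethers and the benzyl ester intact.

Step 8
Reactants: 12 benzyl 3-(2-iodo-5-methoxyphenoxy)-4,6-dimethoxy-2-pentylbenzoate; 13 1,2-epoxyheptane (racemic, 3 equiv); 14 carbon monoxide
Product: 15 benzyl 4,6-dimethoxy-3-[(6-methoxy-1-oxo-3-pentyl-3,4-dihydro-1H-isochromen-8-yl)oxy]-2-pentylbenzoate (racemic at C3)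
Conditions: Pd(OAc)2 (10 mol%), tri(2-furyl)phosphine (22 mol%), norbornene (2 equiv), Cs2CO3 (2.5 equiv), CO (1 atm, balloon), NMP, 80 °C
Reagents that add atoms: none
Why: Proposed new method: zerovalent palladium should insert into the carbon–iodine bond at C8a, norbornene should insert, and carbonate-assisted cleavage of the C4a–H bond should give the aryl–norbornyl palladacycle of divalent palladium, which opens epoxide 13 at its CH2 terminus to a tetravalent palladium alkoxide and forms C4a–C4 by reductive elimination. Norbornene is then expelled by β-carbon elimination because C8a is now flanked on both sides, CO inserts into the aryl–palladium bond, and the tethered secondary alkoxide attacks the acyl group (6-exo-trig acyl substitution, equivalent to C–O reductive elimination from a seven-membered acyl alkoxide palladacycle), closing ring C and returning zerovalent palladium. The closest known reactions are the palladium/norbornene ortho-alkylation of aryl iodides with epoxides, which normally ends in ipso C–O closure to 2,3-dihydrobenzofurans, and Catellani sequences ended by ipso carbonylation; their combination has not been shown. Site selectivity rests on the substrate: the aryloxy group on C8 leaves C4a–H as the only ortho C–H, and ring B carries a methoxy group and the pentyl chain on the two carbons next to its ether carbon, so cyclisation to a dibenzofuran has no C–H to use. The epoxide is attacked at its unsubstituted carbon, so the pentyl group ends on C3; this centre is racemic because 13 is racemic and needs no control, since it is flattened in steps 10 and 11. The selectivity to be won is the order of events (norbornene before CO at the arylpalladium iodide, then CO before direct C–O closure or β-hydride loss from the alkoxide), for which excess norbornene, one atmosphere of CO and a small, weakly donating phosphine are chosen.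

Step 9
Reactants: 15 benzyl 4,6-dimethoxy-3-[(6-methoxy-1-oxo-3-pentyl-3,4-dihydro-1H-isochromen-8-yl)oxy]-2-pentylbenzoate
Product: 16 benzyl 3-[2-(dimethylcarbamoyl)-3-(2-hydroxyheptyl)-5-methoxyphenoxy]-4,6-dimethoxy-2-pentylbenzoate (racemic)
Conditions: Me2NH (2 M in THF), AlMe3, CH2Cl2, 0 to 40 °C; aqueous Rochelle salt work-up
Reagents that add atoms: dimethylamine CNC
Why: Aminolysis of a lactone by a dimethylaluminium amide should open the planar lactone carbonyl, while the twisted 2,6-disubstituted benzyl ester of ring B stays out of reach; C3 remains racemic.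

Step 10
Reactants: 16 benzyl 3-[2-(dimethylcarbamoyl)-3-(2-hydroxyheptyl)-5-methoxyphenoxy]-4,6-dimethoxy-2-pentylbenzoate (used crude)
Product: 17 benzyl 3-[2-(dimethylcarbamoyl)-5-methoxy-3-(2-oxoheptyl)phenoxy]-4,6-dimethoxy-2-pentylbenzoate
Conditions: Dess–Martin periodinane, pyridine, CH2Cl2, 0 °C to rt
Reagents that add atoms: none
Why: Dess–Martin oxidation of the secondary alcohol under pyridine buffering gives the ketone without acid that could close the hydroxy amide back to the lactone.

Step 11
Reactants: 17 benzyl 3-[2-(dimethylcarbamoyl)-5-methoxy-3-(2-oxoheptyl)phenoxy]-4,6-dimethoxy-2-pentylbenzoate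
Product: 18 benzyl 4,6-dimethoxy-3-[(6-methoxy-1-oxo-3-pentyl-1H-isochromen-8-yl)oxy]-2-pentylbenzoate
Conditions: AcOH, 110 °C
Reagents that add atoms: none
Why: Acid-catalysed cyclisation of a 2-(2-oxoalkyl)benzamide: the ketone oxygen (enol form) adds to the protonated tertiary amide, dimethylamine leaves and loss of the C4 proton gives the conjugated isocoumarin, which removes the C3 stereocentre.

Step 12
Reactants: 18 benzyl 4,6-dimethoxy-3-[(6-methoxy-1-oxo-3-pentyl-1H-isochromen-8-yl)oxy]-2-pentylbenzoate
Product: 19 4,6-dihydroxy-3-[(6-hydroxy-1-oxo-3-pentyl-1H-isochromen-8-yl)oxy]-2-pentylbenzoic acid (CNP0439913.0)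
Conditions: BBr3 (10 equiv), pentamethylbenzene (3 equiv), CH2Cl2, −78 °C to rt; ice-water quench
Reagents that add atoms: none
Why: BBr3 cleaves the aryl methyl ethers by bromide attack on the O-methyl of the boron complex and cleaves the benzyl ester through benzyl cation transfer to the pentamethylbenzene scavenger, while the diaryl ether and the enol lactone are inert; the cold aqueous quench avoids decarboxylation of the β-resorcylic acid.

**Compound list**

1 | olivetol (5-pentylbenzene-1,3-diol) | CCCCCc1cc(O)cc(O)c1 | starting material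
2 | 1,3-dimethoxy-5-pentylbenzene | CCCCCc1cc(OC)cc(OC)c1 | intermediate
3 | 2,4-dibromo-1,5-dimethoxy-3-pentylbenzene | CCCCCc1c(Br)c(OC)cc(OC)c1Br | intermediate
4 | (3-bromo-4,6-dimethoxy-2-pentylphenyl)lithium (not isolated) | [Li]c1c(CCCCC)c(Br)c(OC)cc1OC | intermediate
5 | benzyl 3-bromo-4,6-dimethoxy-2-pentylbenzoate | CCCCCc1c(Br)c(OC)cc(OC)c1C(=O)OCc1ccccc1 | intermediate
6 | benzyl 4,6-dimethoxy-2-pentyl-3-(4,4,5,5-tetramethyl-1,3,2-dioxaborolan-2-yl)benzoate (not isolated) | CCCCCc1c(B2OC(C)(C)C(C)(C)O2)c(OC)cc(OC)c1C(=O)OCc1ccccc1 | intermediate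
7 | benzyl 3-hydroxy-4,6-dimethoxy-2-pentylbenzoate | CCCCCc1c(O)c(OC)cc(OC)c1C(=O)OCc1ccccc1 | intermediate
8 | 3-fluoro-4-nitroanisole | COc1ccc([N+](=O)[O-])c(F)c1 | starting material
9 | benzyl 4,6-dimethoxy-3-(5-methoxy-2-nitrophenoxy)-2-pentylbenzoate | CCCCCc1c(Oc2cc(OC)ccc2[N+](=O)[O-])c(OC)cc(OC)c1C(=O)OCc1ccccc1 | intermediate
10 | benzyl 3-(2-amino-5-methoxyphenoxy)-4,6-dimethoxy-2-pentylbenzoate | CCCCCc1c(Oc2cc(OC)ccc2N)c(OC)cc(OC)c1C(=O)OCc1ccccc1 | intermediate
11 | 2-{3-[(benzyloxy)carbonyl]-4,6-dimethoxy-2-pentylphenoxy}-4-methoxybenzenediazonium 4-methylbenzenesulfonate (not isolated) | CCCCCc1c(Oc2cc(OC)ccc2[N+]#N)c(OC)cc(OC)c1C(=O)OCc1ccccc1.Cc1ccc(S(=O)(=O)[O-])cc1 | intermediate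
12 | benzyl 3-(2-iodo-5-methoxyphenoxy)-4,6-dimethoxy-2-pentylbenzoate | CCCCCc1c(Oc2cc(OC)ccc2I)c(OC)cc(OC)c1C(=O)OCc1ccccc1 | intermediate
13 | 1,2-epoxyheptane (2-pentyloxirane, racemic) | CCCCCC1CO1 | starting material
14 | carbon monoxide | [C-]#[O+] | starting material
15 | benzyl 4,6-dimethoxy-3-[(6-methoxy-1-oxo-3-pentyl-3,4-dihydro-1H-isochromen-8-yl)oxy]-2-pentylbenzoate (racemic at C3) | CCCCCC1Cc2cc(OC)cc(Oc3c(OC)cc(OC)c(C(=O)OCc4ccccc4)c3CCCCC)c2C(=O)O1 | intermediate
16 | benzyl 3-[2-(dimethylcarbamoyl)-3-(2-hydroxyheptyl)-5-methoxyphenoxy]-4,6-dimethoxy-2-pentylbenzoate (racemic) | CCCCCC(O)Cc1cc(OC)cc(Oc2c(OC)cc(OC)c(C(=O)OCc3ccccc3)c2CCCCC)c1C(=O)N(C)C | intermediate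
17 | benzyl 3-[2-(dimethylcarbamoyl)-5-methoxy-3-(2-oxoheptyl)phenoxy]-4,6-dimethoxy-2-pentylbenzoate | CCCCCC(=O)Cc1cc(OC)cc(Oc2c(OC)cc(OC)c(C(=O)OCc3ccccc3)c2CCCCC)c1C(=O)N(C)C | intermediate
18 | benzyl 4,6-dimethoxy-3-[(6-methoxy-1-oxo-3-pentyl-1H-isochromen-8-yl)oxy]-2-pentylbenzoate | CCCCCc1cc2cc(OC)cc(Oc3c(OC)cc(OC)c(C(=O)OCc4ccccc4)c3CCCCC)c2c(=O)o1 | intermediate
19 | 4,6-dihydroxy-3-[(6-hydroxy-1-oxo-3-pentyl-1H-isochromen-8-yl)oxy]-2-pentylbenzoic acid (CNP0439913.0) | CCCCCc1cc2cc(O)cc(Oc3c(O)cc(O)c(C(=O)O)c3CCCCC)c2c(=O)o1 | target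

**Step count**

Total: 12 steps. Longest linear sequence: 12 steps, from olivetol 1 to target 19; compounds 8, 13 and 14 enter as single building blocks.

**Steps most likely to fail**

Step 8 (Proposed new method). Several processes may go wrong:
- CO may be taken up by the arylpalladium iodide before norbornene inserts, so that ring A is carbonylated without ortho-alkylation.
- CO may insert into the aryl–norbornyl palladacycle.
- The tethered alkoxide may close directly on the aryl carbon, giving the five-membered cyclic ether without CO.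
- The alkoxide may lose a β-hydride, which reduces the ipso carbon.

The fallback uses known chemistry and sets out from 12. Palladium-catalysed hydroxycarbonylation (Pd(OAc)2, Xantphos, CO, H2O, K2CO3, DMF, 80 °C) should give 2-{3-[(benzyloxy)carbonyl]-4,6-dimethoxy-2-pentylphenoxy}-4-methoxybenzoic acid F1. Its carboxylate then directs the known ortho C–H alkylation of benzoic acids with terminal epoxides by divalent palladium (Pd(OAc)2, N-acetylvaline, KOAc, 13, hexafluoroisopropanol, 60 to 75 °C). The only ortho C–H of F1 is C4a–H, and spontaneous lactonisation returns to the route at 15.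

Step 4. Oxidative addition into the bromide between a methoxy group and the pentyl chain may be slow, so that protodebromination competes, and the oxidation may begin to saponify the ester. The fallback sets out from 3 and installs the oxygen first and the carboxyl last. Aryllithium 4 (n-BuLi, THF, −78 °C) would be trapped with B(OMe)3 as lithium (3-bromo-4,6-dimethoxy-2-pentylphenyl)trimethoxyborate F2. AcOH and 30% H2O2 should oxidise this in the same flask to 3-bromo-4,6-dimethoxy-2-pentylphenol F3. SNAr of F3 on 8 (K2CO3, DMF, 80 °C) should give 2-bromo-1,5-dimethoxy-4-(5-methoxy-2-nitrophenoxy)-3-pentylbenzene F4. Palladium-catalysed benzyloxycarbonylation of its bromide (Pd(OAc)2, Xantphos, CO, BnOH, Na2CO3, toluene, 100 °C) returns to the route at 9.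

Step 9. Attack of the aluminium amide on a lactone carbonyl flanked by the C8 aryloxy group may be sluggish, and the hydroxy amide may close back to the lactone during work-up. The fallback sets out from 15 and goes through an ester instead of an amide. LiOH (THF/H2O, rt) should open the lactone to lithium 2-{3-[(benzyloxy)carbonyl]-4,6-dimethoxy-2-pentylphenoxy}-6-(2-hydroxyheptyl)-4-methoxybenzoate F5. After evaporation, MeI in DMF should alkylate the carboxylate to methyl 2-{3-[(benzyloxy)carbonyl]-4,6-dimethoxy-2-pentylphenoxy}-6-(2-hydroxyheptyl)-4-methoxybenzoate F6. Dess–Martin oxidation (pyridine, CH2Cl2) gives methyl 2-{3-[(benzyloxy)carbonyl]-4,6-dimethoxy-2-pentylphenoxy}-4-methoxy-6-(2-oxoheptyl)benzoate F7. This should close in AcOH at 110 °C with loss of methanol and return to the route at 18, so that 16 and 17 are bypassed.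

**Further compounds**

F1 | step 8 | 2-{3-[(benzyloxy)carbonyl]-4,6-dimethoxy-2-pentylphenoxy}-4-methoxybenzoic acid | CCCCCc1c(Oc2cc(OC)ccc2C(=O)O)c(OC)cc(OC)c1C(=O)OCc1ccccc1
F2 | step 4 | lithium (3-bromo-4,6-dimethoxy-2-pentylphenyl)trimethoxyborate | [Li+].CCCCCc1c(Br)c(OC)cc(OC)c1[B-](OC)(OC)OC
F3 | step 4 | 3-bromo-4,6-dimethoxy-2-pentylphenol | CCCCCc1c(O)c(OC)cc(OC)c1Br
F4 | step 4 | 2-bromo-1,5-dimethoxy-4-(5-methoxy-2-nitrophenoxy)-3-pentylbenzene | CCCCCc1c(Oc2cc(OC)ccc2[N+](=O)[O-])c(OC)cc(OC)c1Br
F5 | step 9 | lithium 2-{3-[(benzyloxy)carbonyl]-4,6-dimethoxy-2-pentylphenoxy}-6-(2-hydroxyheptyl)-4-methoxybenzoate (racemic) | [Li+].CCCCCC(O)Cc1cc(OC)cc(Oc2c(OC)cc(OC)c(C(=O)OCc3ccccc3)c2CCCCC)c1C(=O)[O-]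
F6 | step 9 | methyl 2-{3-[(benzyloxy)carbonyl]-4,6-dimethoxy-2-pentylphenoxy}-6-(2-hydroxyheptyl)-4-methoxybenzoate (racemic) | CCCCCC(O)Cc1cc(OC)cc(Oc2c(OC)cc(OC)c(C(=O)OCc3ccccc3)c2CCCCC)c1C(=O)OC
F7 | step 9 | methyl 2-{3-[(benzyloxy)carbonyl]-4,6-dimethoxy-2-pentylphenoxy}-4-methoxy-6-(2-oxoheptyl)benzoate | CCCCCC(=O)Cc1cc(OC)cc(Oc2c(OC)cc(OC)c(C(=O)OCc3ccccc3)c2CCCCC)c1C(=O)OC
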